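**Retrosynthetic overview**
1. The C4 4-hydroxybenzoate and the C8 angelate go on last; the tertiary carbinol comes from i-Pr addition to a C3 ketone.
2. C3a–H and C4–OH (trans ring fusion) come from reductive opening of a 3a,4-epoxy ketone, made from the enone released by E1cB opening of a 4,8-oxygen bridge.
3. The C6=C7 alkene comes from reductive 1,3-transposition of a bridged C7 enone.
4. Key step: one enantioselective [5+2] cycloaddition of an aromatic 3-oxidopyrylium betaine with 3-methylcyclopent-2-enone forms the seven-membered ring, the quaternary C8a and both ring C–O bonds (five-membered ring bought, seven-membered ring formed here).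
5. The betaine comes from methyl 3-methyl-2-furoate by reduction and Achmatowicz ring expansion.

Assumption: positions use the azulene numbering of the target (C3 tertiary carbinol, C3a ring-fusion CH, C4 benzoate carbinol, C6=C7 alkene, C8 angelate carbinol, C8a quaternary carbon; target = 3R,3aS,4S,8S,8aS). The quinine-derived amine in step 3 is assumed to give the drawn enantiomer; otherwise the quinidine-derived pseudo-enantiomer is used.

**Step 1**
Reactants: 1 methyl 3-methylfuran-2-carboxylate
Product: 2 (3-methylfuran-2-yl)methanol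
Conditions: LiAlH4, THF, 0 °C
Reagents that add atoms: none
Why: Hydride reduction of the ester to the primary alcohol leaves the aromatic furan untouched and creates no stereocentre.

**Step 2**
Reactants: 2 (3-methylfuran-2-yl)methanol
Product: 4 4-methyl-5-oxo-5,6-dihydro-2H-pyran-2-yl acetate (racemic), via hydroxypyranone 3 (not isolated)
Conditions: mCPBA, CH2Cl2, 0 °C to rt; then Ac2O, pyridine, DMAP (cat), 0 °C
Reagents that add atoms: m-chloroperoxybenzoic acid, OOC(=O)c1cccc(Cl)c1; acetic anhydride, CC(=O)OC(C)=O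
Why: Achmatowicz rearrangement: peracid oxidation of the electron-rich furan gives the cis-enedione, which the primary hydroxyl closes to the 6-hydroxypyranone that is acetylated in the same flask, the racemic acetal centre being irrelevant because it is destroyed in step 3.

**Step 3 (key step)**
Reactants: 4 4-methyl-5-oxo-5,6-dihydro-2H-pyran-2-yl acetate; 5 3-methylcyclopent-2-en-1-one
Product: 7 (3aR,4R,8R,8aS)-6,8a-dimethyl-1,2,3a,4,8,8a-hexahydro-4,8-epoxyazulene-3,7-dione, via oxidopyrylium betaine 6 (not isolated)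
Conditions: 9-amino(9-deoxy)epi-quinine (20 mol %), salicylic acid (40 mol %), i-Pr2NEt (1.1 equiv), 5 (5 equiv), CHCl3, 40 °C, 4 added over 12 h
Reagents that add atoms: none
Why: Proposed new method: the amine base eliminates acetic acid from 4 to give the aromatic betaine 6, whose enolate-like C2 adds to the β-carbon of the iminium ion formed from 5 and the chiral primary amine (building the quaternary C8a centre on the face left open by the catalyst), and the resulting enamine carbon then closes onto the oxocarbenium end C6 of the pyrylium in an endo arrangement held by an N–H to oxido hydrogen bond, so that the oxygen bridge, the 8a-methyl and the 3a-hydrogen end up on one face and all four stereocentres are set at once; the closest known reactions are the thermal [5+2] cycloaddition of 3-oxidopyrylium betaines with electron-poor alkenes, iminium-catalysed dipolar cycloadditions of nitrones and azomethine ylides, and primary-amine iminium activation of β-substituted cycloalkenones for quaternary-centre formation, and the 4-methyl group additionally slows the betaine self-dimerisation that normally competes with sluggish alkenes.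

**Step 4**
Reactants: 7 (3aR,4R,8R,8aS)-6,8a-dimethyl-1,2,3a,4,8,8a-hexahydro-4,8-epoxyazulene-3,7-dione
Product: 8 3-[(tert-butyldimethylsilyl)oxy]-6,8a-dimethyl-3a,4,8,8a-tetrahydro-4,8-epoxyazulen-7(1H)-one (C2=C3 silyl enol ether; stereocentres as in 7)
Conditions: LiN(SiMe3)2, THF, −78 °C; then TBSOTf, −78 °C
Reagents that add atoms: tert-butyldimethylsilyl trifluoromethanesulfonate, CC(C)(C)[Si](C)(C)OS(=O)(=O)C(F)(F)F
Why: Kinetic enolisation removes a proton from the unhindered C2 methylene of the cyclopentanone (the C7 enone has no enolisable hydrogen because C8 and C4 are bridgeheads and C6 is vinylic) and O-silylation masks the C3 ketone as its silyl enol ether, so that the two carbonyl groups are differentiated without touching a stereocentre.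

**Step 5**
Reactants: 8 3-[(tert-butyldimethylsilyl)oxy]-6,8a-dimethyl-3a,4,8,8a-tetrahydro-4,8-epoxyazulen-7(1H)-one
Product: 10 3-[(tert-butyldimethylsilyl)oxy]-6,8a-dimethyl-1,3a,4,5,8,8a-hexahydro-4,8-epoxyazulene (C2=C3 and C6=C7 double bonds; stereocentres as in 7), via tosylhydrazone 9 (not isolated)
Conditions: TsNHNH2, THF, 4 Å MS, 50 °C; then catecholborane, CHCl3, 0 °C; then NaOAc·3H2O, 65 °C
Reagents that add atoms: none
Why: Only the C7 carbonyl can now condense with tosylhydrazide, and catecholborane reduction of the conjugated tosylhydrazone followed by acetate-induced loss of sulfinate gives an allylic diazene that expels N2 with hydrogen transfer to C5, moving the alkene cleanly to C6=C7 (Kabalka-type reductive 1,3-transposition of an enone tosylhydrazone, a Wolff–Kishner variant) with no change at any stereocentre.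

**Step 6**
Reactants: 10 3-[(tert-butyldimethylsilyl)oxy]-6,8a-dimethyl-1,3a,4,5,8,8a-hexahydro-4,8-epoxyazulene
Product: 13 (3aR,4S,8S,8aR)-3a,4-epoxy-8-hydroxy-6,8a-dimethyl-1,2,3a,4,5,8-hexahydroazulen-3(8aH)-one, via ketone 11 (not isolated), via hydroxy enone 12 (not isolated)
Conditions: n-Bu4NF, t-BuOOH (3 equiv), THF, 0 °C to rt
Reagents that add atoms: tert-butyl hydroperoxide, CC(C)(C)OO
Why: Fluoride cleaves the silyl enol ether and t-BuOOH protonates the enolate to ketone 11, which opens the oxygen bridge by E1cB elimination of the β-alkoxide (retro-oxa-Michael) to hydroxy enone 12, and this is drained by Weitz–Scheffer epoxidation with t-BuOO− from the face anti to the adjacent angular methyl, placing the new C4–O bond trans to the 8-hydroxyl while the buffering hydroperoxide keeps the medium too weakly basic for alkene migration.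

**Step 7**
Reactants: 13 (3aR,4S,8S,8aR)-3a,4-epoxy-8-hydroxy-6,8a-dimethyl-1,2,3a,4,5,8-hexahydroazulen-3(8aH)-one; 14 angelic acid [(2Z)-2-methylbut-2-enoic acid]
Product: 15 (3aR,4S,8S,8aR)-3a,4-epoxy-6,8a-dimethyl-3-oxo-1,2,3,3a,4,5,8,8a-octahydroazulen-8-yl (2Z)-2-methylbut-2-enoate
Conditions: 14, 2,4,6-Cl3C6H2COCl, Et3N, toluene, rt; then 13, 75 °C
Reagents that add atoms: none
Why: Yamaguchi-type mixed-anhydride esterification without a nucleophilic catalyst acylates the single free (neopentylic) hydroxyl with retention at C8 and without Z to E isomerisation of the angelate.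

**Step 8**
Reactants: 15 (3aR,4S,8S,8aR)-3a,4-epoxy-6,8a-dimethyl-3-oxo-1,2,3,3a,4,5,8,8a-octahydroazulen-8-yl (2Z)-2-methylbut-2-enoate
Product: 16 (3aS,4S,8S,8aS)-4-hydroxy-6,8a-dimethyl-3-oxo-1,2,3,3a,4,5,8,8a-octahydroazulen-8-yl (2Z)-2-methylbut-2-enoate
Conditions: SmI2 (2.5 equiv), THF/MeOH, −90 °C
Reagents that add atoms: none
Why: Electron transfer from SmI2 to the ketone cleaves the α C–O bond of the epoxy ketone to give the β-hydroxy ketone with the C4 configuration of the epoxide, and the samarium enolate is protonated at C3a by MeOH on the face anti to the angular methyl, which gives the trans ring fusion (reductive opening of an α,β-epoxy ketone).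

**Step 9**
Reactants: 16 (3aS,4S,8S,8aS)-4-hydroxy-6,8a-dimethyl-3-oxo-1,2,3,3a,4,5,8,8a-octahydroazulen-8-yl (2Z)-2-methylbut-2-enoate
Product: 17 (3R,3aS,4S,8S,8aS)-3,4-dihydroxy-6,8a-dimethyl-3-(propan-2-yl)-1,2,3,3a,4,5,8,8a-octahydroazulen-8-yl (2Z)-2-methylbut-2-enoate
Conditions: i-PrMgCl (3 equiv), CeCl3, THF, −78 °C
Reagents that add atoms: isopropylmagnesium chloride, CC(C)[Mg]Cl
Why: The weakly basic organocerium reagent (Imamoto-type addition) attacks the cyclopentanone faster than it enolises it or touches the hindered angelate, approaching anti to the axial 8a-methyl so that the new tertiary hydroxyl is cis to that methyl and the isopropyl group trans.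

**Step 10**
Reactants: 17 (3R,3aS,4S,8S,8aS)-3,4-dihydroxy-6,8a-dimethyl-3-(propan-2-yl)-1,2,3,3a,4,5,8,8a-octahydroazulen-8-yl (2Z)-2-methylbut-2-enoate; 18 4-acetoxybenzoyl chloride
Product: 20 (3R,3aS,4S,8S,8aS)-3-hydroxy-4-[(4-hydroxybenzoyl)oxy]-6,8a-dimethyl-3-(propan-2-yl)-1,2,3,3a,4,5,8,8a-octahydroazulen-8-yl (2Z)-2-methylbut-2-enoate, via acetoxybenzoate 19 (not isolated)
Conditions: 18, pyridine, DMAP (cat), CH2Cl2, 0 °C to rt; then pyrrolidine, 0 °C
Reagents that add atoms: none
Why: DMAP-catalysed acylation reaches only the secondary C4 hydroxyl because the tertiary carbinol is inert, and pyrrolidine then cleaves the phenolic acetate by aminolysis much faster than it attacks the two alkyl esters, so no stereocentre is touched.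

**Compound list**
1 | methyl 3-methylfuran-2-carboxylate | COC(=O)c1occc1C | starting material
2 | (3-methylfuran-2-yl)methanol | OCc1occc1C | intermediate
3 | 6-hydroxy-4-methyl-2H-pyran-3(6H)-one (racemic hemiacetal) | O=C1COC(O)C=C1C | intermediate
4 | 4-methyl-5-oxo-5,6-dihydro-2H-pyran-2-yl acetate (racemic) | CC(=O)OC1OCC(=O)C(C)=C1 | intermediate
5 | 3-methylcyclopent-2-en-1-one | CC1=CC(=O)CC1 | starting material
6 | 4-methylpyrylium-3-olate (oxidopyrylium betaine) | Cc1cc[o+]cc1[O-] | intermediate
7 | (3aR,4R,8R,8aS)-6,8a-dimethyl-1,2,3a,4,8,8a-hexahydro-4,8-epoxyazulene-3,7-dione; oxygen bridge, 8a-methyl and 3a-H on one face | O1[C@H]2C(=O)C(C)=C[C@@H]1[C@H]3[C@]2(C)CCC3=O | intermediate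
8 | C2=C3 tert-butyldimethylsilyl enol ether of 7 (C7 enone kept; stereocentres as in 7) | O1[C@H]2C(=O)C(C)=C[C@@H]1[C@H]3[C@]2(C)CC=C3O[Si](C)(C)C(C)(C)C | intermediate
9 | C7 tosylhydrazone of 8 | O1[C@H]2C(=NNS(=O)(=O)c4ccc(C)cc4)C(C)=C[C@@H]1[C@H]3[C@]2(C)CC=C3O[Si](C)(C)C(C)(C)C | intermediate
10 | 3-[(tert-butyldimethylsilyl)oxy]-6,8a-dimethyl-1,3a,4,5,8,8a-hexahydro-4,8-epoxyazulene (C2=C3 and C6=C7; stereocentres as in 7) | O1[C@H]2C=C(C)C[C@@H]1[C@H]3[C@]2(C)CC=C3O[Si](C)(C)C(C)(C)C | intermediate
11 | (3aR,4R,8S,8aS)-6,8a-dimethyl-1,2,3a,4,5,8-hexahydro-4,8-epoxyazulen-3(8aH)-one | O1[C@H]2C=C(C)C[C@@H]1[C@H]3[C@]2(C)CCC3=O | intermediate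
12 | (8S,8aS)-8-hydroxy-6,8a-dimethyl-1,2,5,8-tetrahydroazulen-3(8aH)-one (C3a=C4 enone; 8-OH cis to 8a-methyl) | O[C@H]1C=C(C)CC=C2[C@]1(C)CCC2=O | intermediate
13 | (3aR,4S,8S,8aR)-3a,4-epoxy-8-hydroxy-6,8a-dimethyl-1,2,3a,4,5,8-hexahydroazulen-3(8aH)-one (epoxide oxygen trans to 8a-methyl and 8-OH) | O[C@H]1C=C(C)C[C@@H]3O[C@]32[C@]1(C)CCC2=O | intermediate
14 | angelic acid, (2Z)-2-methylbut-2-enoic acid | C/C=C(/C)C(=O)O | starting material
15 | (3aR,4S,8S,8aR)-3a,4-epoxy-6,8a-dimethyl-3-oxo-1,2,3,3a,4,5,8,8a-octahydroazulen-8-yl (2Z)-2-methylbut-2-enoate | C/C=C(/C)C(=O)O[C@H]1C=C(C)C[C@@H]3O[C@]32[C@]1(C)CCC2=O | intermediate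
16 | (3aS,4S,8S,8aS)-4-hydroxy-6,8a-dimethyl-3-oxo-1,2,3,3a,4,5,8,8a-octahydroazulen-8-yl (2Z)-2-methylbut-2-enoate (trans ring fusion) | C/C=C(/C)C(=O)O[C@H]1C=C(C)C[C@H](O)[C@@H]2[C@]1(C)CCC2=O | intermediate
17 | (3R,3aS,4S,8S,8aS)-3,4-dihydroxy-6,8a-dimethyl-3-(propan-2-yl)-1,2,3,3a,4,5,8,8a-octahydroazulen-8-yl (2Z)-2-methylbut-2-enoate | C/C=C(/C)C(=O)O[C@H]1C=C(C)C[C@H](O)[C@@H]2[C@]1(C)CC[C@@]2(O)C(C)C | intermediate
18 | 4-acetoxybenzoyl chloride | CC(=O)Oc1ccc(cc1)C(Cl)=O | starting material
19 | 4-O-(4-acetoxybenzoyl) derivative of 17 | C/C=C(/C)C(=O)O[C@H]1C=C(C)C[C@H](OC(=O)c2ccc(OC(C)=O)cc2)[C@@H]2[C@]1(C)CC[C@@]2(O)C(C)C | intermediate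
20 | (3R,3aS,4S,8S,8aS)-3-hydroxy-4-[(4-hydroxybenzoyl)oxy]-6,8a-dimethyl-3-(propan-2-yl)-1,2,3,3a,4,5,8,8a-octahydroazulen-8-yl (2Z)-2-methylbut-2-enoate | C/C=C(/C)C(=O)O[C@H]1C=C(C)C[C@H](OC(=O)c2ccc(O)cc2)[C@@H]2[C@]1(C)CC[C@@]2(O)C(C)C | target

**Step count**
Total: 10 steps. Longest linear sequence: 10 steps (1 to 20); 5, 14 and 18 are bought.

**Steps most likely to fail**

Step 3. A β,β-disubstituted enone is a poor partner for the betaine, which may simply dimerise, and neither the enantioselectivity nor the endo preference has precedent. The fallback sets out from 4 (with 5 as the source of a stronger partner) and returns at 7. Compound 5 is α-iodinated (I2, pyridine) to 2-iodo-3-methylcyclopent-2-en-1-one F1 and methoxycarbonylated (CO, MeOH, Pd(OAc)2, PPh3, Et3N) to methyl 2-methyl-5-oxocyclopent-1-ene-1-carboxylate F2. This doubly activated alkene takes up the betaine from 4 under plain Et3N in CH2Cl2 without any catalyst to give the racemic 3a-methoxycarbonyl adduct F3. Krapcho dealkoxycarbonylation (LiCl, wet DMSO, 140 °C) gives racemic 7, and preparative chromatography on a chiral stationary phase removes the mirror-image dione F4 and delivers 7.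

Step 6. The opened hydroxy enone can re-close, its free hydroxyl can attack the new epoxide, and the facial preference of the epoxidation is only predicted. The fallback sets out from 10 and returns at 13. Buffered desilylation (n-Bu4NF, AcOH, THF, 0 °C) gives ketone 11, now isolated. TBSOTf and Et3N (CH2Cl2, −78 to 0 °C) open the bridge with transfer of silicon to the liberated oxygen, giving the 8-silyloxy enone F5, which has no free hydroxyl. Epoxidation (t-BuOOH, DBU) then gives the silylated epoxy ketone F6, and HF·pyridine in THF removes the silyl group to give 13.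

Step 9. The hindered β-hydroxy ketone may be reduced or enolised by the isopropyl reagent, or the esters may be attacked. The fallback sets out from 16 and returns at 17. Isopropenylmagnesium bromide with CeCl3 (THF, −78 °C; no β-hydrogen, so no reduction) gives the isopropenyl carbinol F7, and hydrogenation over RhCl(PPh3)3 (H2, benzene) saturates only the 1,1-disubstituted alkene to give 17.

Further compounds
F1 | step 3 | 2-iodo-3-methylcyclopent-2-en-1-one | CC1=C(I)C(=O)CC1
F2 | step 3 | methyl 2-methyl-5-oxocyclopent-1-ene-1-carboxylate | COC(=O)C1=C(C)CCC1=O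
F3 | step 3 | racemic methyl 6,8a-dimethyl-3,7-dioxo-1,2,3,4,7,8-hexahydro-4,8-epoxyazulene-3a(8aH)-carboxylate (both enantiomers; ester, 8a-methyl and oxygen bridge on one face) | O1[C@H]2C(=O)C(C)=C[C@@H]1[C@@]3(C(=O)OC)[C@]2(C)CCC3=O.O1[C@@H]2C(=O)C(C)=C[C@H]1[C@]3(C(=O)OC)[C@@]2(C)CCC3=O
F4 | step 3 | (3aS,4S,8S,8aR)-6,8a-dimethyl-1,2,3a,4,8,8a-hexahydro-4,8-epoxyazulene-3,7-dione (mirror image of 7) | O1[C@@H]2C(=O)C(C)=C[C@H]1[C@@H]3[C@@]2(C)CCC3=O
F5 | step 6 | (8S,8aS)-8-[(tert-butyldimethylsilyl)oxy]-6,8a-dimethyl-1,2,5,8-tetrahydroazulen-3(8aH)-one | CC(C)(C)[Si](C)(C)O[C@H]1C=C(C)CC=C2[C@]1(C)CCC2=O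
F6 | step 6 | 8-O-tert-butyldimethylsilyl ether of 13 | CC(C)(C)[Si](C)(C)O[C@H]1C=C(C)C[C@@H]3O[C@]32[C@]1(C)CCC2=O
F7 | step 9 | (3S,3aS,4S,8S,8aS)-3,4-dihydroxy-6,8a-dimethyl-3-(prop-1-en-2-yl)-1,2,3,3a,4,5,8,8a-octahydroazulen-8-yl (2Z)-2-methylbut-2-enoate | C/C=C(/C)C(=O)O[C@H]1C=C(C)C[C@H](O)[C@@H]2[C@]1(C)CC[C@@]2(O)C(C)=C
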